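In the early minutes of the eta run, target gained over starting material lost in a stretch of time, the running share (differential selectivity), reads 0.461.

in all of them: partner 0.152 M; second substrate 0.122 M

|  | starting material | remark | time |
|---|---|---|---|
| eta | 0.061 M | run made earlier |  |
| alpha | 0.030 M | run made earlier |  |
| zeta | 0.046 M | run made earlier |  |
| south-east | 0.061 M | a single well-mixed tank run continuously and read at steady state, 80 min in it on average |  |
| east | 0.061 M | plug flow through a tube for 80 min, no back-mixing | 80 min |
| north | 0.061 M | a closed flask charged with all of it at once and left for 80 min | 80 min |
| north-west | 0.061 M (fed, over 40.0 min) | a stirred flask in which starting material is dosed at a steady rate over 40.0 min without added volume, worked up at 80 min | 80 min |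

| run | time / min | target / % | starting material / % |
|---|---|---|---|
| eta | 6.00 | 21.1 | 54.2 |
| eta | 15.0 | 37.1 | 28.3 |
| eta | 30.0 | 47.4 | 13.5 |
| eta | 50.0 | 52.6 | 4.7 |
| alpha | 15.0 | 38.9 | 25.9 |
| alpha | 30.0 | 47.7 | 9.3 |
| alpha | 50.0 | 54.4 | 4.1 |
| alpha | 60.0 | 54.4 | 3.1 |
| zeta | 5.00 | 19.4 | 60.0 |
| zeta | 12.0 | 33.3 | 33.2 |
| zeta | 30.0 | 47.2 | 10.3 |
| zeta | 60.0 | 56.4 | 3.4 |

(scatter of a reading: 1 percentage point)

- the stated concentrations are those of everything mixed, before any reaction; amounts are the same in each set-up
- the feed brings no volume worth counting
- the earlier runs were made in a closed, stirred flask

1. the set-up with the highest amount of target at the outlet or at the end, in percent of the starting material put in ("none" if the first two lie within 2 percentage points) (south-east / east / north / north-west / none)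
2. amount of target at the outlet or at the end, in percent of the starting material put in, south-east
3. amount of target at the outlet or at the end, in percent of the starting material put in, east
4. amount of target at the outlet or at the end, in percent of the starting material put in, north
5. amount of target at the outlet or at the end, in percent of the starting material put in, north-west

That share climbs with the clock, not with the charge. Counted from the start to 30.0 min, it is 0.548 in eta and 0.526 in alpha, although eta holds twice the charge. Pooling the three runs, the stretch ending at 30.0 min reads 0.608. The late share, the running share after 30.0 min, reads 0.963, a reading from small differences. So we join the two ends for north-west, whose dosing moves consumption later, and we take first-order loss on the clock of the closed runs, in fractions of the charge.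

Mean loss constant to 30.0 min, eta: 0.0667 min⁻¹

Held at 30.0 min: 0.324; consumed: 0.426, less than the 86 percentage points consumed by then in eta

Late loss constant, zeta: 0.0369 min⁻¹

Held at 40.0 min: 0.433; at 80 min: 0.0988

Consumed after 30.0 min: 0.475

Target: 69.1 %

The weak link is the leap from 0.608 to 0.963 at 30.0 min. We give the 0.141 consumed in north-west between 30.0 min and the end of the feed the mean of the two shares instead:

Target: 66.6 %

For north, zeta's last reading plus its remainder at the late share gives 59.7 %, so we expect north-west to stand higher; this reckoning puts no number on the tank.

The forecast differs from our reckoning: it says none, with 44 %, 59 %, 59 % and 49 % in the order asked, reading “something dying with time”.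

The north-west flask gives 66.2 %, against 56.0 % in north, 56.0 % in east and 52.0 % in south-east.

    starting material + partner → target (k = 0.350 L mol⁻¹ min⁻¹)
    second substrate + partner → second product (k = 0.100 L mol⁻¹ min⁻¹)
    starting material + second substrate → cross product (k = 0.580 L mol⁻¹ min⁻¹)
    2 second substrate → self-condensation product (k = 0.300 L mol⁻¹ min⁻¹)

North-west ends with 25.0 % of cross product, less than the 42.6 % in north. It also holds 8.80 % of starting material at 80 min; at the late share that remainder would bring the flask to 74.7 %, and left until 800 min it stands at 74.2 %.

The readings are simulated for an exercise, noise included.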